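The easy step is a slope: take two north readings on the straight stretch and turn them into a time.

| setting | east | north | flask |
|---|---|---|---|
| starting material | 0.50 M | 0.50 M | 0.50 M |
| reagent in the second phase | 0.90 equiv | 0.90 equiv | 0.900 equiv |
| protic impurity | 0.025 M | 0.038 M | 0.0250 M |
| remark | the very flask that is asked about, followed so far | run made earlier |  |
| time |  |  | 25 h |
| volume of the second phase over the first |  |  | 1.0 |

- east (time / h: product / %): 0.833: 0; 2.50: 1.4; 5.00: 3.8; 8.00: 4.7; 10.0: 7.0
- north (time / h: product / %): 5.00: 3.2; 10.0: 6.6; 15.0: 9.8; 20.0: 13.6; 25.0: 14.7

(each reading ± 0.5 percentage points)

- in the second phase: reagent in the second phase; everything else is in the first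
- charges count per volume of the first phase; a concentration in a rate is the amount of a species over the volume of its own phase; every rate counts per litre of the first phase
- the numbers in the tables scatter by 0.5 percentage points (one standard deviation)
- the earlier runs hold the two phases in the same ratio of volumes as the flask asked about

- grey: doubling the transfer coefficient of the reagent in the second phase, all else as stated
- red: doubling the amount of reagent in the second phase, all else as stated

- amount of product at 25 h, in percent of the starting material charged
- the change that raises the amount of product at 25 h, in percent of the starting material charged most ("none" if none brings more than 2 percentage points) (grey / red / none)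
- amount of product at 25 h, in percent of the starting material charged, after grey

Between 5.00 h and 20.0 h the north run gains 10 percentage points. That gives 144 h, and this conversion time, the hours the whole charge of starting material needs at that pace, is what two chemists now argue over. East, with less impurity, reads 134 h.

The first says the pace is what crosses from the second phase, the rate-limiting step being transfer. Her line gives 17.4% at 25 h, and grey doubles that to 34.7%.

The second objects. East's impurity is 5.00% of the starting material, so if it took the crossing reagent first, at this pace, product would wait 7.21 h. Yet east reads 3.8% at 5.00 h, earlier than that wait allows. So he puts the slow step in the first phase: starting material decays pseudo-first-order with the conversion time as its time constant. I reckon with him: 15.9% at 25 h, and doubling the reagent gives 29.3%; this reckoning holds no transfer coefficient, so it says nothing of grey.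

The forecast takes his side: 16%, red as the best change, 16.3% after grey. In its words: “Doubling transfer only shortens the lag”.

The flask gives 16.0%. The change red adds 13 points, grey adds 0.3 points, reaching 16.3%.

    reagent in the reaction phase ⇌ reagent in the second phase, rate k1*([reagent in the reaction phase] - [reagent in the second phase]/K1) per volume of the first phase (partition coefficient = 0.580, kL = 1.05 × 10⁻⁴ s⁻¹)
    starting material + reagent in the reaction phase → product (k = 8.29 × 10⁻⁶ L mol⁻¹ s⁻¹)
    starting material + protic impurity → quenched substrate (k = 3.04 × 10⁻⁴ L mol⁻¹ s⁻¹)

The inverse of the transfer coefficient is 2.65 h, and the conversion time as read from north is 54.3 times longer. The crossing view gets the time before 2.50 h in this flask: reagent in the reaction phase already stands at 0.258 M by then and at 0.257 M at 12.5 h.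

A neighbour flask charges 0.20 M of starting material at the same equivalents, so the reagent shrinks with it and the conversion time stretches to 361 h, which gives 6.69% at 25 h. The computed neighbour gives 6.76%.

All runs are simulated for an exercise.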